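**Plan**

Ring numbering used below: dienone ring C1 (ring C=O), C2 (hexanoyl), C3 (OH), C4 (quaternary), C5 (OH), C6 (CH2Ar).

- Cuts, in order: the two C–C bonds of the methylene bridge (CH2–C6 and CH2–aryl); then C1–C2 and C2–C3, which takes C2 out together with its hexanoyl group as the carbon of a diazoketone; then the C4–prenyl bond.
- Enabling feature: C2 lies between the two oxygen-bearing carbons C1 and C3. Without it, C1, C3, C4, C5, C6 form a cyclopentane-1,2,4-trione, and C4 sits between the carbonyls of a 2,2-disubstituted cyclopentane-1,3-dione that is Cs-symmetric before the third oxygen is placed.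
- Forward: prenylation of 2-methylcyclopentane-1,3-dione, ketoreductase desymmetrization, oxidation to a 4-allyloxy ene-dione, one-carbon enlargement of the five- to the six-membered ring that brings in C2 with the hexanoyl group, deallylation, and the methylene bridge to the aromatic ring last.
- Stereochemistry: the single stereocenter (C4, R) comes from the enzymatic reduction; none of its four bonds is touched afterwards.

Key step: step 9

Remark: a ketoreductase giving the (2R) series of 4 is assumed to be found by panel screening; the carbinol configuration is immaterial because that carbon is oxidized in step 6. Enolized compounds are drawn as one tautomer.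

**Route**

Step 1
Reactants: 1 2-methylcyclopentane-1,3-dione; 2 1-bromo-3-methylbut-2-ene
Product: 3 2-methyl-2-(3-methylbut-2-en-1-yl)cyclopentane-1,3-dione
Conditions: NaOH (1 M aq), Bu4NI (5 mol %), rt
Reagents that add atoms: none
Why: C-alkylation of the stabilized 1,3-diketone enolate in water, the classical route to 2,2-dialkylcyclopentane-1,3-diones; the product is Cs-symmetric and has no stereocenter.

Step 2
Reactants: 3 2-methyl-2-(3-methylbut-2-en-1-yl)cyclopentane-1,3-dione
Product: 4 (2R,3S)-3-hydroxy-2-methyl-2-(3-methylbut-2-en-1-yl)cyclopentan-1-one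
Conditions: ketoreductase (NADPH-dependent, panel enzyme selective for the 2R,3S isomer), NADP+ (cat.), i-PrOH (10 vol %), KH2PO4/K2HPO4 buffer pH 7, 30 °C
Reagents that add atoms: none
Why: enzymatic desymmetrization of a prochiral 2,2-disubstituted 1,3-dione by a ketoreductase, in which choice of one enantiotopic carbonyl sets C2 (R) and hydride delivery to one face sets C3 (S), with isopropanol recycling the cofactor.

Step 3
Reactants: 4 (2R,3S)-3-hydroxy-2-methyl-2-(3-methylbut-2-en-1-yl)cyclopentan-1-one
Product: 5 (2R,3S,5RS)-3,5-dihydroxy-2-methyl-2-(3-methylbut-2-en-1-yl)cyclopentan-1-one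
Conditions: KN(SiMe3)2 (2.3 equiv), THF, −78 °C; 2-(phenylsulfonyl)-3-phenyloxaziridine, −78 °C; aq NH4Cl
Reagents that add atoms: 2-(phenylsulfonyl)-3-phenyloxaziridine, O=S(=O)(c1ccccc1)N1OC1c1ccccc1
Why: only C5 can be enolized (C2 is quaternary), and the alkoxide–enolate dianion should be hydroxylated by the N-sulfonyloxaziridine (Davis enolate oxidation); the new carbinol center forms as a mixture that is erased in step 4.

Step 4
Reactants: 5 (2R,3S,5RS)-3,5-dihydroxy-2-methyl-2-(3-methylbut-2-en-1-yl)cyclopentan-1-one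
Product: 6 (4S,5R)-2,4-dihydroxy-5-methyl-5-(3-methylbut-2-en-1-yl)cyclopent-2-en-1-one
Conditions: Cu(OAc)2 (10 mol %), air, MeOH, rt
Reagents that add atoms: none
Why: copper-catalysed aerobic acyloin oxidation is selective for the α-hydroxy ketone over the isolated secondary alcohol, and the 1,2-dione formed should enolize to the diosphenol in the only direction open to it.

Step 5
Reactants: 6 (4S,5R)-2,4-dihydroxy-5-methyl-5-(3-methylbut-2-en-1-yl)cyclopent-2-en-1-one
Product: 7 (4S,5R)-4-hydroxy-5-methyl-5-(3-methylbut-2-en-1-yl)-2-(prop-2-en-1-yloxy)cyclopent-2-en-1-one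
Conditions: allyl bromide, K2CO3, acetone, rt
Reagents that add atoms: allyl bromide, C=CCBr
Why: Williamson O-alkylation of the acidic diosphenol hydroxyl, which the secondary alcohol does not undergo under carbonate; the allyl group fixes the enol double bond and masks this oxygen until step 10.

Step 6
Reactants: 7 (4S,5R)-4-hydroxy-5-methyl-5-(3-methylbut-2-en-1-yl)-2-(prop-2-en-1-yloxy)cyclopent-2-en-1-one
Product: 8 (2R)-2-methyl-2-(3-methylbut-2-en-1-yl)-4-(prop-2-en-1-yloxy)cyclopent-4-ene-1,3-dione
Conditions: Dess–Martin periodinane, NaHCO3, CH2Cl2, 0 °C to rt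
Reagents that add atoms: none
Why: buffered Dess–Martin oxidation of the allylic alcohol; the quaternary carbon keeps its configuration because the two flanking carbonyls remain different (one next to C–O-allyl, one next to CH).

Step 7
Reactants: 9 hexanoyl chloride
Product: 10 1-diazoheptan-2-one
Conditions: Me3SiCHN2 (2 equiv), MeCN/THF, 0 °C to rt
Reagents that add atoms: (trimethylsilyl)diazomethane, C[Si](C)(C)C=[N+]=[N-]
Why: acylation of the diazomethane equivalent by the acid chloride followed by loss of the silyl group, the standard preparation of terminal α-diazoketones.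

Step 8
Reactants: 8 (2R)-2-methyl-2-(3-methylbut-2-en-1-yl)-4-(prop-2-en-1-yloxy)cyclopent-4-ene-1,3-dione; 10 1-diazoheptan-2-one
Product: 11 1-diazo-1-[(1RS,5S)-1-hydroxy-5-methyl-5-(3-methylbut-2-en-1-yl)-4-oxo-2-(prop-2-en-1-yloxy)cyclopent-2-en-1-yl]heptan-2-one
Conditions: 10 (1.5 equiv), LiN(iPr)2, THF, −78 °C; then 8, −78 °C; AcOH quench at −78 °C
Reagents that add atoms: none
Why: aldol-type addition of a lithiated α-diazoketone to a ketone; the non-enolizable ene-dione should be attacked at the carbonyl next to the allyloxy-bearing carbon, since the other carbonyl is a deactivated vinylogous ester, and the new carbinol center (mixture) is consumed in step 9.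

Step 9
Reactants: 11 1-diazo-1-[(1RS,5S)-1-hydroxy-5-methyl-5-(3-methylbut-2-en-1-yl)-4-oxo-2-(prop-2-en-1-yloxy)cyclopent-2-en-1-yl]heptan-2-one
Product: 12 (6S)-4-hexanoyl-5-hydroxy-6-methyl-6-(3-methylbut-2-en-1-yl)-3-(prop-2-en-1-yloxy)cyclohexa-2,4-dien-1-one
Conditions: Rh2(OAc)4 (1 mol %), CH2Cl2, 0 °C to rt
Reagents that add atoms: none
Why: Rh2(OAc)4 turns the diazo group into a rhodium carbenoid next to the tertiary carbinol, and the hydroxyl oxygen pushes the ring bond from the carbinol carbon to the allyloxy-bearing carbon onto the carbenoid carbon (1,2-shift with loss of N2), so the carbinol carbon becomes the ketone and the hexanoyl-bearing carbon is inserted between the two oxygenated carbons, enlarging the five- to the six-membered ring. The closest known reaction type is the Rh2(OAc)4-catalysed one-carbon ring expansion of diazo aldol adducts of cycloalkanones and cycloalkenones (β-hydroxy-α-diazo carbonyl compounds to ring-enlarged β-dicarbonyl compounds), in which sp2 carbons migrate in preference to alkyl carbons. The six-membered ring is not closed end to end but arises by migration of a ring bond (a three-centre 1,2-shift), so no Baldwin mode applies. No new stereocenter remains: the carbinol center is consumed, the new ring CH enolizes into the triketone system, and the quaternary center is a spectator whose four bonds are untouched. The step needs the alkoxyvinyl carbon to migrate and not the quaternary carbon, which is secured because the migrating carbon is sp2 and carries an oxygen lone pair while the quaternary carbon is neopentyl-like and α to a ketone; it also needs the shift to outrun carbenoid addition to the prenyl or allyl double bond, which the neighbouring free hydroxyl favours.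

Step 10
Reactants: 12 (6S)-4-hexanoyl-5-hydroxy-6-methyl-6-(3-methylbut-2-en-1-yl)-3-(prop-2-en-1-yloxy)cyclohexa-2,4-dien-1-one
Product: 13 (4R)-2-hexanoyl-3,5-dihydroxy-4-methyl-4-(3-methylbut-2-en-1-yl)cyclohexa-2,5-dien-1-one
Conditions: Pd(PPh3)4 (3 mol %), morpholine (1.2 equiv), THF, rt; pH 4 buffer work-up
Reagents that add atoms: none
Why: Tsuji–Trost deallylation, in which the vinylogous allyl ester ionizes to a π-allyl palladium complex and a stabilized triketone enolate and morpholine takes the allyl group; the conditions are neutral, so the prenyl group and the stereocenter are not affected.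

Step 11
Reactants: 14 1-(2,4,6-trihydroxyphenyl)butan-1-one
Product: 15 1-(2,6-dihydroxy-4-methoxyphenyl)butan-1-one
Conditions: Me2SO4 (1.0 equiv), K2CO3, acetone, reflux
Reagents that add atoms: dimethyl sulfate, COS(=O)(=O)OC
Why: selective Williamson methylation of the para hydroxyl, since the two ortho hydroxyls are hydrogen-bonded to the ketone and less nucleophilic.

Step 12
Reactants: 13 (4R)-2-hexanoyl-3,5-dihydroxy-4-methyl-4-(3-methylbut-2-en-1-yl)cyclohexa-2,5-dien-1-one; 15 1-(2,6-dihydroxy-4-methoxyphenyl)butan-1-one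
Product: 18 (4R)-6-[(3-butanoyl-2,4-dihydroxy-6-methoxyphenyl)methyl]-2-hexanoyl-3,5-dihydroxy-4-methyl-4-(3-methylbut-2-en-1-yl)cyclohexa-2,5-dien-1-one, via Mannich base 16 (not isolated), via methylidene trione 17 (not isolated)
Conditions: Me2N=CH2+ I− (1.05 equiv), CH2Cl2, rt; then 15 (3 equiv), 1,4-dioxane, 80 °C
Reagents that add atoms: N,N-dimethylmethyleneiminium iodide (Eschenmoser's salt), C[N+](C)=C.[I-]
Why: Mannich reaction at C6, the only nucleophilic ring carbon of 13, then thermal loss of dimethylamine to the methylidene trione and Friedel–Crafts-type conjugate addition of the electron-rich arene at one of its two equivalent free positions, with excess 15 suppressing double alkylation; the stereocenter is not involved.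

**Compound list**

1 | 2-methylcyclopentane-1,3-dione | CC1C(=O)CCC1=O | starting material
2 | 1-bromo-3-methylbut-2-ene | CC(C)=CCBr | starting material
3 | 2-methyl-2-(3-methylbut-2-en-1-yl)cyclopentane-1,3-dione | CC1(CC=C(C)C)C(=O)CCC1=O | intermediate
4 | (2R,3S)-3-hydroxy-2-methyl-2-(3-methylbut-2-en-1-yl)cyclopentan-1-one | O=C1CC[C@H](O)[C@@]1(C)CC=C(C)C | intermediate
5 | (2R,3S,5RS)-3,5-dihydroxy-2-methyl-2-(3-methylbut-2-en-1-yl)cyclopentan-1-one | O=C1C(O)C[C@H](O)[C@@]1(C)CC=C(C)C | intermediate
6 | (4S,5R)-2,4-dihydroxy-5-methyl-5-(3-methylbut-2-en-1-yl)cyclopent-2-en-1-one | O=C1C(O)=C[C@H](O)[C@@]1(C)CC=C(C)C | intermediate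
7 | (4S,5R)-4-hydroxy-5-methyl-5-(3-methylbut-2-en-1-yl)-2-(prop-2-en-1-yloxy)cyclopent-2-en-1-one | C=CCOC1=C[C@H](O)[C@@](C)(CC=C(C)C)C1=O | intermediate
8 | (2R)-2-methyl-2-(3-methylbut-2-en-1-yl)-4-(prop-2-en-1-yloxy)cyclopent-4-ene-1,3-dione | C=CCOC1=CC(=O)[C@@](C)(CC=C(C)C)C1=O | intermediate
9 | hexanoyl chloride | CCCCCC(=O)Cl | starting material
10 | 1-diazoheptan-2-one | CCCCCC(=O)C=[N+]=[N-] | intermediate
11 | 1-diazo-1-[(1RS,5S)-1-hydroxy-5-methyl-5-(3-methylbut-2-en-1-yl)-4-oxo-2-(prop-2-en-1-yloxy)cyclopent-2-en-1-yl]heptan-2-one | C=CCOC1=CC(=O)[C@@](C)(CC=C(C)C)C1(O)C(=[N+]=[N-])C(=O)CCCCC | intermediate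
12 | (6S)-4-hexanoyl-5-hydroxy-6-methyl-6-(3-methylbut-2-en-1-yl)-3-(prop-2-en-1-yloxy)cyclohexa-2,4-dien-1-one | CCCCCC(=O)C1=C(O)[C@](C)(CC=C(C)C)C(=O)C=C1OCC=C | intermediate
13 | (4R)-2-hexanoyl-3,5-dihydroxy-4-methyl-4-(3-methylbut-2-en-1-yl)cyclohexa-2,5-dien-1-one | CCCCCC(=O)C1=C(O)[C@](C)(CC=C(C)C)C(O)=CC1=O | intermediate
14 | 1-(2,4,6-trihydroxyphenyl)butan-1-one | CCCC(=O)c1c(O)cc(O)cc1O | starting material
15 | 1-(2,6-dihydroxy-4-methoxyphenyl)butan-1-one | CCCC(=O)c1c(O)cc(OC)cc1O | intermediate
16 | (4R)-6-[(dimethylamino)methyl]-2-hexanoyl-3,5-dihydroxy-4-methyl-4-(3-methylbut-2-en-1-yl)cyclohexa-2,5-dien-1-one (Mannich base, formed in the flask) | CCCCCC(=O)C1=C(O)[C@](C)(CC=C(C)C)C(O)=C(CN(C)C)C1=O | intermediate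
17 | (6S)-4-hexanoyl-5-hydroxy-6-methyl-6-(3-methylbut-2-en-1-yl)-2-methylidenecyclohex-4-ene-1,3-dione (formed in the flask) | CCCCCC(=O)C1=C(O)[C@](C)(CC=C(C)C)C(=O)C(=C)C1=O | intermediate
18 | (4R)-6-[(3-butanoyl-2,4-dihydroxy-6-methoxyphenyl)methyl]-2-hexanoyl-3,5-dihydroxy-4-methyl-4-(3-methylbut-2-en-1-yl)cyclohexa-2,5-dien-1-one | CCCCCC(=O)C1=C(O)[C@](C)(CC=C(C)C)C(O)=C(Cc2c(OC)cc(O)c(C(=O)CCC)c2O)C1=O | target

**Step count and risks**

Total steps: 12. Longest linear sequence: 10 (steps 1–6, 8, 9, 10, 12).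

Steps most likely to fail:

1. Step 9. The carbenoid may add to the prenyl double bond (a five-membered-ring cyclopropanation is geometrically possible), or the quaternary carbon may migrate in place of the alkoxyvinyl carbon. The fallback is a carbene-free semipinacol ring enlargement that sets out from 8. Addition of (E)-hept-1-en-1-yllithium (from (E)-1-iodohept-1-ene and t-BuLi, THF, −78 °C) to the same carbonyl should give the tertiary allylic alcohol 4-[(1E)-hept-1-en-1-yl]-4-hydroxy-5-methyl-5-(3-methylbut-2-en-1-yl)-3-(prop-2-en-1-yloxy)cyclopent-2-en-1-one F1. Hydroxyl-directed epoxidation with VO(acac)2 and t-BuOOH should give the epoxy alcohol 4-hydroxy-5-methyl-5-(3-methylbut-2-en-1-yl)-4-(3-pentyloxiran-2-yl)-3-(prop-2-en-1-yloxy)cyclopent-2-en-1-one F2. BF3·OEt2 at −78 °C should then shift the alkoxyvinyl ring carbon onto the epoxide carbon, giving the ring-enlarged β-hydroxy ketone 6-(1-hydroxyhexyl)-2-methyl-2-(3-methylbut-2-en-1-yl)-5-(prop-2-en-1-yloxy)cyclohex-4-ene-1,3-dione F3. Dess–Martin oxidation of F3 returns to the route at 12.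

2. Step 8. The lithiated diazoketone may add to the wrong carbonyl or in conjugate fashion, or the adduct may revert before quench. The fallback sets out from 7, where only one carbonyl is present. Silylation (t-BuMe2SiOTf, 2,6-lutidine) should give (4S,5R)-4-[(tert-butyldimethylsilyl)oxy]-5-methyl-5-(3-methylbut-2-en-1-yl)-2-(prop-2-en-1-yloxy)cyclopent-2-en-1-one F4. Addition of lithiated 10 should give the diazo alcohol 1-diazo-1-[4-[(tert-butyldimethylsilyl)oxy]-1-hydroxy-5-methyl-5-(3-methylbut-2-en-1-yl)-2-(prop-2-en-1-yloxy)cyclopent-2-en-1-yl]heptan-2-one F5. Rh2(OAc)4 should enlarge the ring to the silyl ether 5-[(tert-butyldimethylsilyl)oxy]-2-hexanoyl-1-hydroxy-6-methyl-6-(3-methylbut-2-en-1-yl)-3-(prop-2-en-1-yloxy)cyclohexa-1,3-diene F6. Bu4NF buffered with AcOH should free the allylic alcohol 2-hexanoyl-6-methyl-6-(3-methylbut-2-en-1-yl)-3-(prop-2-en-1-yloxy)cyclohexa-1,3-diene-1,5-diol F7. Dess–Martin oxidation of F7 returns to the route at 12.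

3. Step 12. The methylidene trione may self-condense, or the arene may be alkylated twice. The fallback reverses the roles of the partners and sets out from 15. Aminomethylation of 15 with Eschenmoser's salt (1 equiv) should give the aryl Mannich base 1-{3-[(dimethylamino)methyl]-2,6-dihydroxy-4-methoxyphenyl}butan-1-one F8. Heating F8 with 13 in 1,4-dioxane should release dimethylamine and let the enolized trione add at its C6 to the benzylic carbon, coming back to the route at 18.

**Further compounds**

F1 | step 9 | 4-[(1E)-hept-1-en-1-yl]-4-hydroxy-5-methyl-5-(3-methylbut-2-en-1-yl)-3-(prop-2-en-1-yloxy)cyclopent-2-en-1-one (quaternary center as in 8) | C=CCOC1=CC(=O)[C@@](C)(CC=C(C)C)C1(O)/C=C/CCCCC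
F2 | step 9 | 4-hydroxy-5-methyl-5-(3-methylbut-2-en-1-yl)-4-(3-pentyloxiran-2-yl)-3-(prop-2-en-1-yloxy)cyclopent-2-en-1-one (quaternary center as in 8) | C=CCOC1=CC(=O)[C@@](C)(CC=C(C)C)C1(O)C2OC2CCCCC
F3 | step 9 | 6-(1-hydroxyhexyl)-2-methyl-2-(3-methylbut-2-en-1-yl)-5-(prop-2-en-1-yloxy)cyclohex-4-ene-1,3-dione (quaternary center as in 12) | CCCCCC(O)C1C(=O)[C@](C)(CC=C(C)C)C(=O)C=C1OCC=C
F4 | step 8 | (4S,5R)-4-[(tert-butyldimethylsilyl)oxy]-5-methyl-5-(3-methylbut-2-en-1-yl)-2-(prop-2-en-1-yloxy)cyclopent-2-en-1-one | C=CCOC1=C[C@H](O[Si](C)(C)C(C)(C)C)[C@@](C)(CC=C(C)C)C1=O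
F5 | step 8 | 1-diazo-1-[4-[(tert-butyldimethylsilyl)oxy]-1-hydroxy-5-methyl-5-(3-methylbut-2-en-1-yl)-2-(prop-2-en-1-yloxy)cyclopent-2-en-1-yl]heptan-2-one (ring centers as in F4, carbinol center as a mixture) | C=CCOC1=C[C@H](O[Si](C)(C)C(C)(C)C)[C@@](C)(CC=C(C)C)C1(O)C(=[N+]=[N-])C(=O)CCCCC
F6 | step 8 | 5-[(tert-butyldimethylsilyl)oxy]-2-hexanoyl-1-hydroxy-6-methyl-6-(3-methylbut-2-en-1-yl)-3-(prop-2-en-1-yloxy)cyclohexa-1,3-diene (centers as in F4) | CCCCCC(=O)C1=C(O)[C@](C)(CC=C(C)C)[C@@H](O[Si](C)(C)C(C)(C)C)C=C1OCC=C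
F7 | step 8 | 2-hexanoyl-6-methyl-6-(3-methylbut-2-en-1-yl)-3-(prop-2-en-1-yloxy)cyclohexa-1,3-diene-1,5-diol (centers as in F4) | CCCCCC(=O)C1=C(O)[C@](C)(CC=C(C)C)[C@@H](O)C=C1OCC=C
F8 | step 12 | 1-{3-[(dimethylamino)methyl]-2,6-dihydroxy-4-methoxyphenyl}butan-1-one | CCCC(=O)c1c(O)cc(OC)c(CN(C)C)c1O
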